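The route rests on cutting the cyclohexene ring (C1–C6) at C3–C4 and C5–C6. The key step exploits the 1,4 relationship, across the C1=C2 alkene, between C1 with its acetoxymethyl carbon and the lone ring stereocentre C4: a catalytic enantioselective Diels–Alder reaction of a 2-(silyloxymethyl)butadiene with trifluoroethyl acrylate closes the ring, places both substituents and sets C4 in one operation, the ester carbon becoming C7. The precursor is an achiral silyl-protected dienol made in one flask from isoprene monoxide. C7 then comes from catalytic allylation of the derived methyl ketone, and C11 from a chiral-pool allylic alcohol joined at C9=C10 by cross-metathesis.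

Key step: step 2

Remark: atoms are numbered as in the target (ring C1–C6 with the acetoxymethyl carbon on C1, side chain C7–C11 on C4); the absolute sense of the two catalyst-controlled steps (2 and 4) is assigned by analogy with the parent substrates and, both catalyst antipodes being commercial, is to be confirmed on butadiene and on cyclohexyl methyl ketone before the real substrates are committed.

Step 1
Reactants: 1 isoprene monoxide (2-methyl-2-vinyloxirane, racemic)
Product: 3 triisopropyl[(2-methylidenebut-3-en-1-yl)oxy]silane, via lithium 2-methylidenebut-3-en-1-olate 2 (not isolated)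
Conditions: LDA (1.2 equiv), Et2O, 0 °C → rt; then TIPSCl (1.2 equiv), THF, 0 °C → rt
Reagents that add atoms: triisopropylsilyl chloride, CC(C)[Si](Cl)(C(C)C)C(C)C; lithium diisopropylamide, [Li+].CC(C)[N-]C(C)C (lithium is carried only in intermediate 2)
Why: Lithium amide-induced epoxide-to-allylic-alcohol isomerisation can only remove a methyl hydrogen here, so ring opening should give the dienyl alkoxide 2, which is O-silylated in the same flask before the volatile, dimerisation-prone dienol has to be handled.

Step 2
Reactants: 3 triisopropyl[(2-methylidenebut-3-en-1-yl)oxy]silane; 4 trifluoroethyl acrylate (2,2,2-trifluoroethyl prop-2-enoate)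
Product: 5 (R)-2,2,2-trifluoroethyl 4-{[(triisopropylsilyl)oxy]methyl}cyclohex-3-ene-1-carboxylate
Conditions: (3aS)-1-(2-methylphenyl)-3,3-diphenyltetrahydro-1H,3H-pyrrolo[1,2-c][1,3,2]oxazaborole N-protonated by HN(SO2CF3)2 (10–20 mol%), CH2Cl2 (concentrated), 0 °C → rt
Reagents that add atoms: none
Why: The N-protonated oxazaborolidine binds the acrylate carbonyl at boron, lowers its LUMO and screens one enantioface of the s-trans acrylate, and the diene then adds in one suprafacial [4+2] cycloaddition in which the C5–C6 bond runs ahead of the C3–C4 bond. The closest known reaction type is the chiral oxazaborolidinium-catalysed Diels–Alder reaction of butadiene and 2-substituted butadienes with trifluoroethyl acrylate. Ring C1–C6 is closed by this intermolecular cycloaddition itself, both ring bonds arising in the same step through a boat-like six-membered transition state, so no separate cyclisation has to be steered. C4 is set by the catalyst alone: by analogy with butadiene, where the (S)-catalyst leads to the (R)-ester, the (S)-catalyst should give (R)-5, whose carbonyl-bearing carbon has the same substituent ranking. The step needs para regioselectivity, secured because the diene terminus next to the CH2OSi-bearing carbon (future C6) has the larger HOMO coefficient and bonds to the acrylate β-carbon (C5), and it needs enantioface selectivity, secured by the catalyst; no endo/exo question arises since only one stereocentre is formed. The electron-poor trifluoroethyl ester gives enough reactivity for a diene that is no more electron-rich than isoprene, and the bulky TIPS ether keeps the ether oxygen off boron.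

Step 3
Reactants: 5 (R)-2,2,2-trifluoroethyl 4-{[(triisopropylsilyl)oxy]methyl}cyclohex-3-ene-1-carboxylate
Product: 7 methyl ketone 1-[(1R)-4-{[(triisopropylsilyl)oxy]methyl}cyclohex-3-en-1-yl]ethan-1-one, via N-methoxy-N-methylamide 6 (not isolated)
Conditions: MeNH(OMe)·HCl (1.5 equiv), iPrMgCl (3 equiv), THF, −20 °C; then MeMgBr (3 equiv), −20 → 0 °C; aq. NH4Cl
Reagents that add atoms: methylmagnesium bromide, C[Mg]Br; N,O-dimethylhydroxylamine hydrochloride, CNOC.Cl (its atoms are carried only in intermediate 6)
Why: Magnesium amide aminolysis of the activated ester (Weinreb amide formation) followed by Grignard addition to the chelated amide should stop at the ketone after work-up, and the low temperature and the absence of free ketone in the basic medium protect the C4 stereocentre from enolisation.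

Step 4
Reactants: 7 methyl ketone 1-[(1R)-4-{[(triisopropylsilyl)oxy]methyl}cyclohex-3-en-1-yl]ethan-1-one
Product: 8 (2S)-2-[(1R)-4-{[(triisopropylsilyl)oxy]methyl}cyclohex-3-en-1-yl]pent-4-en-2-ol
Conditions: allylB(pin) (1.5 equiv), CuF2·2H2O (3 mol%), (R,R)-iPr-DuPHOS (6 mol%; the antipode if the test run of the remark shows the opposite sense), La(OiPr)3 (4.5 mol%), DMF, −40 °C; aq. work-up
Reagents that add atoms: allylboronic acid pinacol ester, C=CCB1OC(C)(C)C(C)(C)O1
Why: Catalytic enantioselective allylboration of a ketone: the allylcopper species formed from allylB(pin) adds through a cyclic transition state in which the chiral bisphosphine distinguishes the methyl group from the branched ring carbon and delivers allyl to the Si face of C7 to set (S), the nearly symmetric C4 exerting no bias, and the C7 epimer is a diastereomer that can be removed.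

Step 5
Reactants: 9 (S)-2-methylglycidol, [(2S)-2-methyloxiran-2-yl]methanol
Product: 10 tert-butyl{[(2R)-2-methyloxiran-2-yl]methoxy}diphenylsilane
Conditions: TBDPSCl, imidazole, CH2Cl2, 0 °C → rt
Reagents that add atoms: tert-butyldiphenylsilyl chloride, CC(C)(C)[Si](Cl)(c1ccccc1)c1ccccc1
Why: Standard silylation of a primary alcohol under non-alkoxide conditions avoids the Payne rearrangement; the quaternary centre is untouched and only its descriptor changes.

Step 6
Reactants: 10 tert-butyl{[(2R)-2-methyloxiran-2-yl]methoxy}diphenylsilane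
Product: 11 (2R)-1-[(tert-butyldiphenylsilyl)oxy]-2-methylbut-3-en-2-ol
Conditions: Me3S+ I− (4 equiv), nBuLi (3.8 equiv), THF, −10 °C → rt
Reagents that add atoms: trimethylsulfonium iodide, C[S+](C)C.[I-]
Why: One-carbon homologation of an epoxide to an allylic alcohol with dimethylsulfonium methylide: the ylide opens the epoxide at its CH2 terminus and the sulfonium betaine eliminates dimethyl sulfide, so the C–O bond at the quaternary carbon is never broken and its configuration (the future C11) is retained.

Step 7
Reactants: 8 (2S)-2-[(1R)-4-{[(triisopropylsilyl)oxy]methyl}cyclohex-3-en-1-yl]pent-4-en-2-ol; 11 (2R)-1-[(tert-butyldiphenylsilyl)oxy]-2-methylbut-3-en-2-ol (3 equiv)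
Product: 12 (2R,3E,6S)-1-[(tert-butyldiphenylsilyl)oxy]-2-methyl-6-[(1R)-4-{[(triisopropylsilyl)oxy]methyl}cyclohex-3-en-1-yl]hept-3-ene-2,6-diol
Conditions: second-generation Hoveyda–Grubbs catalyst RuCl2(H2IMes)(=CH-C6H4-2-OiPr) (5–10 mol%), CH2Cl2, 40 °C, argon sweep
Reagents that add atoms: none
Why: Olefin cross-metathesis between a reactive terminal homoallylic alkene and an excess of a hindered tertiary allylic alcohol that does not homodimerise should favour the cross product, the quaternary allylic carbon enforcing E geometry at C9=C10, while the trisubstituted, unstrained ring alkene stays out of the reaction.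

Step 8
Reactants: 12 (2R,3E,6S)-1-[(tert-butyldiphenylsilyl)oxy]-2-methyl-6-[(1R)-4-{[(triisopropylsilyl)oxy]methyl}cyclohex-3-en-1-yl]hept-3-ene-2,6-diol
Product: 13 (2R,3E,6S)-6-[(1R)-4-(hydroxymethyl)cyclohex-3-en-1-yl]-2-methylhept-3-ene-1,2,6-triol
Conditions: Bu4NF (3 equiv), THF, 0 °C → rt
Reagents that add atoms: none
Why: Fluoride-driven cleavage of both primary silyl ethers proceeds under non-acidic conditions that spare the ionisable tertiary allylic alcohol at C11.

Step 9
Reactants: 13 (2R,3E,6S)-6-[(1R)-4-(hydroxymethyl)cyclohex-3-en-1-yl]-2-methylhept-3-ene-1,2,6-triol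
Product: 14 {(4R)-4-[(2S,4E,6R)-7-(acetyloxy)-2,6-dihydroxy-6-methylhept-4-en-2-yl]cyclohex-1-en-1-yl}methyl acetate (target)
Conditions: Ac2O (2.5 equiv), pyridine, CH2Cl2, 0 °C → rt (no DMAP)
Reagents that add atoms: acetic anhydride, CC(=O)OC(C)=O
Why: Acetylation with acetic anhydride and pyridine without an acyl-transfer catalyst is selective for the two primary hydroxyls, the two tertiary alcohols being too hindered to react, so the target should result with all three stereocentres untouched.

Compound list
1 | isoprene monoxide (2-methyl-2-vinyloxirane, racemic) | CC1(C=C)CO1 | starting material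
2 | lithium 2-methylidenebut-3-en-1-olate | [Li+].[O-]CC(=C)C=C | intermediate
3 | triisopropyl[(2-methylidenebut-3-en-1-yl)oxy]silane | C=CC(=C)CO[Si](C(C)C)(C(C)C)C(C)C | intermediate
4 | 2,2,2-trifluoroethyl prop-2-enoate (trifluoroethyl acrylate) | C=CC(=O)OCC(F)(F)F | starting material
5 | (R)-2,2,2-trifluoroethyl 4-{[(triisopropylsilyl)oxy]methyl}cyclohex-3-ene-1-carboxylate | CC(C)[Si](C(C)C)(C(C)C)OCC1=CC[C@H](C(=O)OCC(F)(F)F)CC1 | intermediate
6 | (R)-N-methoxy-N-methyl-4-{[(triisopropylsilyl)oxy]methyl}cyclohex-3-ene-1-carboxamide | CC(C)[Si](C(C)C)(C(C)C)OCC1=CC[C@H](C(=O)N(C)OC)CC1 | intermediate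
7 | 1-[(1R)-4-{[(triisopropylsilyl)oxy]methyl}cyclohex-3-en-1-yl]ethan-1-one | CC(C)[Si](C(C)C)(C(C)C)OCC1=CC[C@H](C(C)=O)CC1 | intermediate
8 | (2S)-2-[(1R)-4-{[(triisopropylsilyl)oxy]methyl}cyclohex-3-en-1-yl]pent-4-en-2-ol | CC(C)[Si](C(C)C)(C(C)C)OCC1=CC[C@H]([C@@](C)(O)CC=C)CC1 | intermediate
9 | (S)-2-methylglycidol, [(2S)-2-methyloxiran-2-yl]methanol | C[C@]1(CO)CO1 | starting material
10 | tert-butyl{[(2R)-2-methyloxiran-2-yl]methoxy}diphenylsilane | C[C@]1(CO[Si](c2ccccc2)(c2ccccc2)C(C)(C)C)CO1 | intermediate
11 | (2R)-1-[(tert-butyldiphenylsilyl)oxy]-2-methylbut-3-en-2-ol | C[C@](O)(CO[Si](c1ccccc1)(c1ccccc1)C(C)(C)C)C=C | intermediate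
12 | (2R,3E,6S)-1-[(tert-butyldiphenylsilyl)oxy]-2-methyl-6-[(1R)-4-{[(triisopropylsilyl)oxy]methyl}cyclohex-3-en-1-yl]hept-3-ene-2,6-diol | CC(C)[Si](C(C)C)(C(C)C)OCC1=CC[C@H]([C@@](C)(O)C/C=C/[C@@](C)(O)CO[Si](c2ccccc2)(c2ccccc2)C(C)(C)C)CC1 | intermediate
13 | (2R,3E,6S)-6-[(1R)-4-(hydroxymethyl)cyclohex-3-en-1-yl]-2-methylhept-3-ene-1,2,6-triol | OCC1=CC[C@H]([C@@](C)(O)C/C=C/[C@@](C)(O)CO)CC1 | intermediate
14 | {(4R)-4-[(2S,4E,6R)-7-(acetyloxy)-2,6-dihydroxy-6-methylhept-4-en-2-yl]cyclohex-1-en-1-yl}methyl acetate | CC(=O)OCC1=CC[C@H]([C@@](C)(O)C/C=C/[C@@](C)(O)COC(C)=O)CC1 | target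

Total steps: 9 (steps 5 and 6 build the side-chain fragment). Longest linear sequence: 7 steps (1, 2, 3, 4, 7, 8, 9).

Steps most likely to fail

Step 2. The catalyst may discriminate the acrylate faces poorly with this diene, or the cationic acid may oligomerise the diene before cycloaddition. The fallback lets an auxiliary carry the chirality; it sets out from 3 and returns at 6. (4S)-4-Benzyl-1,3-oxazolidin-2-one is N-acylated (MeMgBr, then acryloyl chloride, THF, −78 °C) to (4S)-3-acryloyl-4-benzyl-1,3-oxazolidin-2-one F1. Compounds 3 and F1 under Et2AlCl (1.4 equiv, CH2Cl2, −78 °C) should give the imide cycloadduct (4S)-4-benzyl-3-[(1R)-4-{[(triisopropylsilyl)oxy]methyl}cyclohex-3-ene-1-carbonyl]-1,3-oxazolidin-2-one F2, the diene adding anti to the benzyl group of the aluminium-chelated s-cis acrylimide, which corresponds to (R) at the ring carbon. LiOH/H2O2 (THF–H2O, 0 °C) releases the auxiliary and gives (1R)-4-{[(triisopropylsilyl)oxy]methyl}cyclohex-3-ene-1-carboxylic acid F3. 1,1′-Carbonyldiimidazole, then MeNH(OMe)·HCl (CH2Cl2, rt), gives 6, which takes MeMgBr as in step 3.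

Step 4. Face selection at C7 may be low, because the catalyst must tell a methyl group from a secondary ring carbon without help from C4. The fallback sets the C7–O stereocentre by methylene transfer instead of allyl transfer; it sets out from 7 and returns at 8. Dimethyloxosulfonium methylide epoxidation catalysed by LaLi3(binaphthoxide)3 with a triarylphosphine oxide additive (THF, rt; BINOL antipode chosen for the (2R)-oxirane) should give (2R)-2-methyl-2-[(1R)-4-{[(triisopropylsilyl)oxy]methyl}cyclohex-3-en-1-yl]oxirane F4. Vinylmagnesium bromide with catalytic CuI (copper iodide; THF, −30 °C) opens it at the CH2 terminus to give 8.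

Step 7. Metathesis at the congested allylic carbinol of 11 may be too slow, so that 8 merely homodimerises. The fallback makes the C9=C10 alkene from an alkyne and C11 by carbonyl addition; it sets out from 7 and returns at 13.
- Copper-catalysed enantioselective propargylation of 7 with allenyl-B(pin) (CuOAc, chiral bisphosphine, LiOiPr/iPrOH, THF, low temperature) should give (2S)-2-[(1R)-4-{[(triisopropylsilyl)oxy]methyl}cyclohex-3-en-1-yl]pent-4-yn-2-ol F5.
- Silylation (TESOTf, 2,6-lutidine, CH2Cl2) gives triethyl{[(2S)-2-[(1R)-4-{[(triisopropylsilyl)oxy]methyl}cyclohex-3-en-1-yl]pent-4-yn-2-yl]oxy}silane F6.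
- Hydroxyacetone with TBDPSCl/imidazole gives 1-[(tert-butyldiphenylsilyl)oxy]propan-2-one F7.
- syn-Hydrozirconation of F6 with Cp2Zr(H)Cl, transmetalation with Me2Zn and Ti(OiPr)4-promoted addition of the (E)-alkenylzinc to F7 under a chiral bis(sulfonamide) diol ligand should give (2R,3E,6S)-1-[(tert-butyldiphenylsilyl)oxy]-2-methyl-6-[(triethylsilyl)oxy]-6-[(1R)-4-{[(triisopropylsilyl)oxy]methyl}cyclohex-3-en-1-yl]hept-3-en-2-ol F8. The E-alkene is fixed by the hydrometalation, and C11 epimers are diastereomers that can be separated.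
- Bu4NF (THF) removes all three silyl groups to give 13.

Further compounds
F1 | step 2 | (4S)-3-acryloyl-4-benzyl-1,3-oxazolidin-2-one | C=CC(=O)N1[C@@H](Cc2ccccc2)COC1=O
F2 | step 2 | (4S)-4-benzyl-3-[(1R)-4-{[(triisopropylsilyl)oxy]methyl}cyclohex-3-ene-1-carbonyl]-1,3-oxazolidin-2-one | CC(C)[Si](C(C)C)(C(C)C)OCC1=CC[C@H](C(=O)N2[C@@H](Cc3ccccc3)COC2=O)CC1
F3 | step 2 | (1R)-4-{[(triisopropylsilyl)oxy]methyl}cyclohex-3-ene-1-carboxylic acid | CC(C)[Si](C(C)C)(C(C)C)OCC1=CC[C@H](C(=O)O)CC1
F4 | step 4 | (2R)-2-methyl-2-[(1R)-4-{[(triisopropylsilyl)oxy]methyl}cyclohex-3-en-1-yl]oxirane | CC(C)[Si](C(C)C)(C(C)C)OCC1=CC[C@H]([C@@]2(C)OC2)CC1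
F5 | step 7 | (2S)-2-[(1R)-4-{[(triisopropylsilyl)oxy]methyl}cyclohex-3-en-1-yl]pent-4-yn-2-ol | CC(C)[Si](C(C)C)(C(C)C)OCC1=CC[C@H]([C@@](C)(O)CC#C)CC1
F6 | step 7 | triethyl{[(2S)-2-[(1R)-4-{[(triisopropylsilyl)oxy]methyl}cyclohex-3-en-1-yl]pent-4-yn-2-yl]oxy}silane | CC(C)[Si](C(C)C)(C(C)C)OCC1=CC[C@H]([C@@](C)(O[Si](CC)(CC)CC)CC#C)CC1
F7 | step 7 | 1-[(tert-butyldiphenylsilyl)oxy]propan-2-one | CC(=O)CO[Si](c1ccccc1)(c1ccccc1)C(C)(C)C
F8 | step 7 | (2R,3E,6S)-1-[(tert-butyldiphenylsilyl)oxy]-2-methyl-6-[(triethylsilyl)oxy]-6-[(1R)-4-{[(triisopropylsilyl)oxy]methyl}cyclohex-3-en-1-yl]hept-3-en-2-ol | CC(C)[Si](C(C)C)(C(C)C)OCC1=CC[C@H]([C@@](C)(O[Si](CC)(CC)CC)C/C=C/[C@@](C)(O)CO[Si](c2ccccc2)(c2ccccc2)C(C)(C)C)CC1
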